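South holds twice the acidic substrate of the violet run under the same held gas, so when you repeat it, watch how long that charge has to wait.

common to all: electrophile 0.0221 M; gas 2.7 mM (held)
- violet: acidic substrate 0.011 M; temperature 100 °C; run made earlier
- south: acidic substrate 0.021 M; temperature 100 °C; time 10 h
- north: acidic substrate 0.021 M; temperature 60 °C; time 10 h
- north-west: acidic substrate 0.021 M; at 60 °C until 8.0 h, from then on at 100 °C; time 10 h
- west: acidic substrate 0.021 M; temperature 80 °C; time 10 h

- violet (time / h: target / %): 0.667: 10.7; 1.33: 23.1; 2.00: 34.4; 2.50: 42.8; 3.00: 51.4

(readings scatter by 0.3 percentage points)

- at the start none of the gas is in solution
- the earlier runs do not show what temperature does; that part of a forecast is a guess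

- the flask that comes out highest in amount of target, in percent of the acidic substrate charged, or "all alike" when all lie within 1.5 percentage points (south / north / north-west / west / all alike)
- target at the end, in percent of the acidic substrate charged, south
- target at the end, in percent of the acidic substrate charged, north
- target at the end, in percent of the acidic substrate charged, north-west
- target at the end, in percent of the acidic substrate charged, west

1. The violet readings run nearly straight, reaching 51.4 % of the charge after 3.00 h. I read that as a steady pace in amount made per hour.

2. At that pace south needs 11.1 h. Call this the feed time, the charge divided by the pace read from violet.

3. My bound from above for south is the time allowed over the feed time, 89.7 %. It assumes that the pace lasts and that waiting substrate comes to no harm.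

4. My bound from below assumes that south opens as violet did. What violet made by its last reading is 26.9 % of the south charge.

5. Now put the upper bound back in. To reach it, substrate must wait through most of the run, while violet's feed time is 5.84 h. The readings stop too early to show that such waiting is harmless, so I commit to the bracket and not to a point. The earlier runs do not show what temperature does, so I set no bracket for the other flasks.

6. The forecast names south, with 86 % for south, 6 % for north, 23 % for north-west and 25 % for west. Its ground is “probably set by the held gas”. Its south figure lies inside my bracket, close under the top.

7. The flasks give 34.0 % for south, 73.2 % for north, 77.3 % for north-west and 54.1 % for west, so north-west comes out highest. South lands inside the bracket, near its bottom.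

    acidic substrate + free base ⇌ protonated base + anion, settled at all times (K = 15.0, ΔH = 11.0 kJ mol⁻¹)
    electrophile + anion → target (k = 18.0 M⁻¹ min⁻¹, Ea = 45.0 kJ mol⁻¹)
    gas ⇌ free base, rate k3*(csat - [free base]) (kL = 0.0120 min⁻¹)
    2 acidic substrate → homo dimer (k = 0.550 M⁻¹ min⁻¹, Ea = 69.0 kJ mol⁻¹)
    (constants at 100 °C)

The pace read from violet is the passage of gas into free base. The main reason for south's shortfall is the step from acidic substrate to homo dimer: without it south gives 88.5 % instead of 34.0 %. Half of that dimer turnover in south is done by 0.372 h, far inside the feed time of 11.1 h. In a neighbour of south charged with 0.0084 M, the feed time is 4.46 h, shorter than the 10 h allowed, so the upper bound is the whole charge. That neighbour gives 64.3 %, with 35.7 % as homo dimer.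

(The runs were computed for an exercise, noise included.)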